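**Plan**
- Retrosynthetic cuts: the ester to the acid; the prenyl C–C bond at the quaternary ring carbon C8 (dearomative allylation of an aromatic chromene); the pyran O1–C2 bond with a hydrogen shift, which contracts the 2,2-dimethyl-2H-pyran to its 2-isopropenyl-2,3-dihydrofuran isomer; the aryl–CH2 bond of the side chain; the dihydrofuran to an aryl iodide plus isoprene; the side-chain C4–C5 bond.
- Forward order: the benzene ring is bought as 2,4,6-trihydroxybenzophenone, the five-membered oxygen ring is annulated with isoprene, the side chain is cross-coupled, the five-membered ring is expanded to the six-membered pyran, and the carbocycle is dearomatised last.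
- Enabling feature: in the dihydrofuran, O1–C2 is allylic to the isopropenyl group, C3 carries two benzylic hydrogens and O1 is para to the benzoyl carbonyl. O1 can therefore leave, a C3–H can be lost, and the same C5H8 unit can re-close through its tertiary carbon to the conjugated isomer O1–C2(Me)2–C3=C4–C4a=C8a.
- Stereochemistry: side-chain C5 (R in the target) comes from an (S)-4-benzyloxazolidinone-controlled deconjugative alkylation. The quaternary C8 (S) comes from the chiral diphosphine ligand in the palladium-catalysed dearomative prenylation. The dihydrofuran C2 centre is uncontrolled and is erased in the ring expansion.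
- The acetates on the two phenols beside the benzoyl group serve the cross-coupling and leave only the ring oxygen able to close the pyran.

Key step: step 9

Remark: ethyl (2E)-4-bromo-2-methylbut-2-enoate and prenyl acetate are taken as purchasable, and the target is handled as the 7-hydroxy-5-oxo enol tautomer of the given structure.

**Route**

Step 1
Reactants: 1 (4S)-4-benzyl-1,3-oxazolidin-2-one; 2 3-methylbut-2-enoyl chloride
Product: 3 (4S)-4-benzyl-3-(3-methylbut-2-enoyl)-1,3-oxazolidin-2-one
Conditions: n-BuLi (1.05 equiv), THF, –78 °C; then 2, –78 to 0 °C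
Reagents that add atoms: none
Why: N-acylation of the lithiated oxazolidinone with the acid chloride attaches the auxiliary, and no stereocentre is formed.

Step 2
Reactants: 3; 4 ethyl (2E)-4-bromo-2-methylbut-2-enoate
Product: 5 ethyl (2E,5S)-5-{[(4S)-4-benzyl-2-oxo-1,3-oxazolidin-3-yl]carbonyl}-2,6-dimethylhepta-2,6-dienoate
Conditions: NaN(SiMe3)2 (1.1 equiv), THF, –78 °C; then 4 (1.3 equiv), –78 to –45 °C
Reagents that add atoms: none
Why: γ-Deprotonation should give the sodium-chelated (Z)-dienolate, which is alkylated at its α-carbon by SN2 displacement of the allylic bromide on the face away from the benzyl group (oxazolidinone-auxiliary deconjugative alkylation), so that C5 is set as (S) and the isopropenyl group is unveiled.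

Step 3
Reactants: 5
Product: 6 ethyl (2E,5S)-5-(hydroxymethyl)-2,6-dimethylhepta-2,6-dienoate
Conditions: NaBH4 (4 equiv), THF/H2O (4:1), 0 °C to rt
Reagents that add atoms: none
Why: Borohydride reduces the activated N-acyl imide to the primary alcohol and releases the auxiliary (reductive auxiliary removal), while the conjugated ethyl ester should be left and the stereocentre is no longer α to a carbonyl.

Step 4
Reactants: 6
Product: 7 ethyl (2E,5S)-5-(iodomethyl)-2,6-dimethylhepta-2,6-dienoate
Conditions: I2, PPh3, imidazole, CH2Cl2, 0 °C to rt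
Reagents that add atoms: iodine, II
Why: Appel-type iodination (Garegg–Samuelsson conditions) converts the primary alcohol into the iodide by SN2 at a non-stereogenic carbon.

Step 5
Reactants: 8 (2,4,6-trihydroxyphenyl)(phenyl)methanone
Product: 10 (3-bromo-5-iodo-2,4,6-trihydroxyphenyl)(phenyl)methanone, via 3-bromo-2,4,6-trihydroxybenzophenone 9 (not isolated)
Conditions: NBS (1.0 equiv, slow addition), MeCN, –40 °C; then NIS (1.05 equiv), –40 to 0 °C
Reagents that add atoms: N-bromosuccinimide, O=C1CCC(=O)N1Br; N-iodosuccinimide, O=C1CCC(=O)N1I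
Why: Electrophilic aromatic halogenation places bromine and then iodine on the two equivalent free ring positions, bromine first so that the softer iodinating agent does not exchange it, which gives two halogens of different reactivity towards palladium.

Step 6
Reactants: 10; 11 isoprene (2-methylbuta-1,3-diene)
Product: 12 [7-bromo-4,6-dihydroxy-2-(prop-1-en-2-yl)-2,3-dihydro-1-benzofuran-5-yl](phenyl)methanone (racemic at C2)
Conditions: 11 (5 equiv), Pd(OAc)2 (5 mol %), n-Bu4NCl (1 equiv), NaHCO3 (2.5 equiv), DMF, 60 °C, sealed tube
Reagents that add atoms: none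
Why: In this Larock heteroannulation of a 1,3-diene, zerovalent palladium should insert into the C–I bond only, the aryl group adds to the unsubstituted vinyl terminus of isoprene, and the η3-allyl is captured at its internal carbon by the most acidic phenoxide (para to the benzoyl group) in a 5-exo closure; the C2 centre forms without control and is later erased.

Step 7
Reactants: 12
Product: 13 5-benzoyl-7-bromo-2-(prop-1-en-2-yl)-2,3-dihydro-1-benzofuran-4,6-diyl diacetate (racemic at C2)
Conditions: Ac2O (3 equiv), pyridine, DMAP (10 mol %), CH2Cl2, rt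
Reagents that add atoms: acetic anhydride, CC(=O)OC(C)=O
Why: DMAP-catalysed O-acetylation masks both hydrogen-bonded phenols, which removes the acidic protons before the organozinc step, activates the aryl bromide and later leaves the ring oxygen as the only phenol that can close the pyran.

Step 8
Reactants: 13; 7
Product: 15 ethyl (2E,5R)-5-{[4,6-diacetoxy-5-benzoyl-2-(prop-1-en-2-yl)-2,3-dihydro-1-benzofuran-7-yl]methyl}-2,6-dimethylhepta-2,6-dienoate (both C2 epimers of the dihydrofuran), via alkylzinc iodide 14 (not isolated)
Conditions: 7, Zn dust (3 equiv, activated by BrCH2CH2Br and Me3SiCl), LiCl, THF, 40 °C; then 13, Pd(OAc)2 (3 mol %), SPhos (6 mol %), THF, 40 °C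
Reagents that add atoms: none
Why: Zinc insertion into the primary C–I bond followed by Negishi sp3–sp2 coupling joins the side chain to C7; the zinc-bearing carbon is not stereogenic, so the adjacent centre is carried over unchanged (its descriptor becomes R only through the change in substituent priorities), and esters, acetates and the allylic aryl ether should be tolerated at this temperature.

Step 9
Reactants: 15
Product: 17 ethyl (2E,5R)-5-[(5,7-diacetoxy-6-benzoyl-2,2-dimethyl-2H-chromen-8-yl)methyl]-2,6-dimethylhepta-2,6-dienoate, via ring-opened dienyl phenol 16 (not isolated)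
Conditions: Pd(PPh3)4 (5 mol %), PhCO2H (20 mol %), 1,4-dioxane (degassed), 80 °C
Reagents that add atoms: none
Why: Proposed new method: zerovalent palladium is expected to ionise the allylic O1–C2 bond of the dihydrofuran (the leaving phenoxide is para to the benzoyl group and flanked by two acetoxy groups), and β-hydride loss of a benzylic C3–H from the η3-(2-methylallyl)palladium phenoxide opens the five-membered ring to the (E)-3-methylbuta-1,3-dienyl phenol 16; the palladium hydride, held by PhCO2H, then adds to the terminal CH2 of the diene and the phenol oxygen closes on the CMe2 end of the new η3-allyl. The closest known reaction types are the Tsuji–Trost ionisation of allyl aryl ethers with elimination to 1,3-dienes, the palladium/carboxylic acid hydroalkoxylation of 1,3-dienes and the cyclisation of ortho-(3-methylbutadienyl)phenols to 2,2-dimethylchromenes. The pyran ring closes by 6-endo attack of O1 on the allyl terminus after syn–anti isomerisation of the allyl; closure at the benzylic terminus would need a four-membered ring and closure back to the five-membered or to a seven-membered ether stays reversible, so the conjugated, unstrained chromene is the sink. No stereocentre is formed: the uncontrolled C2 centre is erased and the (5R) centre of the side chain carries no ionisable allylic bond. The step needs closure on the right oxygen and reaction at one allylic C–O bond only; the phenols beside the benzoyl group are acetates, so only O1 is free to close, and the other alkenes of 15 have no allylic leaving group.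

Step 10
Reactants: 17
Product: 18 ethyl (2E,5R)-5-[(6-benzoyl-5,7-dihydroxy-2,2-dimethyl-2H-chromen-8-yl)methyl]-2,6-dimethylhepta-2,6-dienoate
Conditions: K2CO3 (0.3 equiv), EtOH, 0 °C to rt
Reagents that add atoms: none
Why: Base-catalysed ethanolysis (transesterification) should remove the two aryl acetates much faster than it touches the conjugated ethyl ester, and ethanol as solvent keeps that ester unchanged.

Step 11
Reactants: 18; 19 3-methylbut-2-en-1-yl acetate (prenyl acetate)
Product: 20 ethyl (2E,5R)-5-{[(8S)-6-benzoyl-7-hydroxy-2,2-dimethyl-8-(3-methylbut-2-en-1-yl)-5-oxo-5,8-dihydro-2H-chromen-8-yl]methyl}-2,6-dimethylhepta-2,6-dienoate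
Conditions: 19 (1.3 equiv), Pd2(dba)3·CHCl3 (2.5 mol %), (R,R)-DACH-phenyl diphosphine ligand [N,N'-((1R,2R)-cyclohexane-1,2-diyl)bis(2-(diphenylphosphanyl)benzamide)] (7.5 mol %), Cs2CO3 (1.0 equiv), THF, 0 °C
Reagents that add atoms: none
Why: In this palladium-catalysed asymmetric allylic alkylation with dearomatisation (Tsuji–Trost type), the phenoxide should attack through C8 (between the 7-oxygen and O1, which keeps the chromene conjugation and the benzoyl-flanked enolised tricarbonyl unit) on the unsubstituted terminus of the η3-prenyl complex, and the chiral pocket of the ligand selects the face so that the quaternary centre forms as (8S); the ligand antipode to be used is the one that a pilot run with both shows to give this face.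

Step 12
Reactants: 20
Product: 21 (2E,5R)-5-{[(8S)-6-benzoyl-7-hydroxy-2,2-dimethyl-8-(3-methylbut-2-en-1-yl)-5-oxo-5,8-dihydro-2H-chromen-8-yl]methyl}-2,6-dimethylhepta-2,6-dienoic acid (CNP0333091.1)
Conditions: LiOH·H2O (5 equiv), THF/H2O (3:1), 35 °C; then 1 M HCl to pH 3
Reagents that add atoms: lithium hydroxide, [Li+].[OH-]
Why: Saponification of the ethyl ester, during which the acylated trione is held as its unreactive enolate so that neither retro-Claisen cleavage nor epimerisation is expected, and acidification returns the enol and the free acid.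

**Compound list**

1 | (4S)-4-benzyl-1,3-oxazolidin-2-one | O=C1N[C@@H](Cc2ccccc2)CO1 | starting material
2 | 3-methylbut-2-enoyl chloride | CC(C)=CC(Cl)=O | starting material
3 | (4S)-4-benzyl-3-(3-methylbut-2-enoyl)-1,3-oxazolidin-2-one | CC(C)=CC(=O)N1[C@@H](Cc2ccccc2)COC1=O | intermediate
4 | ethyl (2E)-4-bromo-2-methylbut-2-enoate | CCOC(=O)/C(C)=C/CBr | starting material
5 | ethyl (2E,5S)-5-{[(4S)-4-benzyl-2-oxo-1,3-oxazolidin-3-yl]carbonyl}-2,6-dimethylhepta-2,6-dienoate | C=C(C)[C@H](C/C=C(\C)C(=O)OCC)C(=O)N1[C@@H](Cc2ccccc2)COC1=O | intermediate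
6 | ethyl (2E,5S)-5-(hydroxymethyl)-2,6-dimethylhepta-2,6-dienoate | C=C(C)[C@H](C/C=C(\C)C(=O)OCC)CO | intermediate
7 | ethyl (2E,5S)-5-(iodomethyl)-2,6-dimethylhepta-2,6-dienoate | C=C(C)[C@H](C/C=C(\C)C(=O)OCC)CI | intermediate
8 | (2,4,6-trihydroxyphenyl)(phenyl)methanone | O=C(c1ccccc1)c1c(O)cc(O)cc1O | starting material
9 | (3-bromo-2,4,6-trihydroxyphenyl)(phenyl)methanone (not isolated) | O=C(c1ccccc1)c1c(O)cc(O)c(Br)c1O | intermediate
10 | (3-bromo-5-iodo-2,4,6-trihydroxyphenyl)(phenyl)methanone | O=C(c1ccccc1)c1c(O)c(I)c(O)c(Br)c1O | intermediate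
11 | isoprene (2-methylbuta-1,3-diene) | C=CC(C)=C | starting material
12 | [7-bromo-4,6-dihydroxy-2-(prop-1-en-2-yl)-2,3-dihydro-1-benzofuran-5-yl](phenyl)methanone (racemic at C2) | C=C(C)C1Cc2c(O)c(C(=O)c3ccccc3)c(O)c(Br)c2O1 | intermediate
13 | 5-benzoyl-7-bromo-2-(prop-1-en-2-yl)-2,3-dihydro-1-benzofuran-4,6-diyl diacetate (racemic at C2) | C=C(C)C1Cc2c(OC(C)=O)c(C(=O)c3ccccc3)c(OC(C)=O)c(Br)c2O1 | intermediate
14 | [(2S,4E)-6-ethoxy-5-methyl-6-oxo-2-(prop-1-en-2-yl)hex-4-en-1-yl]zinc iodide (not isolated) | C=C(C)[C@H](C/C=C(\C)C(=O)OCC)C[Zn]I | intermediate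
15 | ethyl (2E,5R)-5-{[4,6-diacetoxy-5-benzoyl-2-(prop-1-en-2-yl)-2,3-dihydro-1-benzofuran-7-yl]methyl}-2,6-dimethylhepta-2,6-dienoate (both C2 epimers of the dihydrofuran) | C=C(C)[C@H](C/C=C(\C)C(=O)OCC)Cc1c(OC(C)=O)c(C(=O)c2ccccc2)c(OC(C)=O)c2CC(C(C)=C)Oc12 | intermediate
16 | ethyl (2E,5R)-5-({2,4-diacetoxy-3-benzoyl-6-hydroxy-5-[(1E)-3-methylbuta-1,3-dien-1-yl]phenyl}methyl)-2,6-dimethylhepta-2,6-dienoate (not isolated) | C=C(C)[C@H](C/C=C(\C)C(=O)OCC)Cc1c(OC(C)=O)c(C(=O)c2ccccc2)c(OC(C)=O)c(/C=C/C(C)=C)c1O | intermediate
17 | ethyl (2E,5R)-5-[(5,7-diacetoxy-6-benzoyl-2,2-dimethyl-2H-chromen-8-yl)methyl]-2,6-dimethylhepta-2,6-dienoate | C=C(C)[C@H](C/C=C(\C)C(=O)OCC)Cc1c(OC(C)=O)c(C(=O)c2ccccc2)c(OC(C)=O)c2C=CC(C)(C)Oc12 | intermediate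
18 | ethyl (2E,5R)-5-[(6-benzoyl-5,7-dihydroxy-2,2-dimethyl-2H-chromen-8-yl)methyl]-2,6-dimethylhepta-2,6-dienoate | C=C(C)[C@H](C/C=C(\C)C(=O)OCC)Cc1c(O)c(C(=O)c2ccccc2)c(O)c2C=CC(C)(C)Oc12 | intermediate
19 | 3-methylbut-2-en-1-yl acetate (prenyl acetate) | CC(C)=CCOC(C)=O | starting material
20 | ethyl (2E,5R)-5-{[(8S)-6-benzoyl-7-hydroxy-2,2-dimethyl-8-(3-methylbut-2-en-1-yl)-5-oxo-5,8-dihydro-2H-chromen-8-yl]methyl}-2,6-dimethylhepta-2,6-dienoate | C=C(C)[C@H](C/C=C(\C)C(=O)OCC)C[C@@]1(CC=C(C)C)C(O)=C(C(=O)c2ccccc2)C(=O)C2=C1OC(C)(C)C=C2 | intermediate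
21 | (2E,5R)-5-{[(8S)-6-benzoyl-7-hydroxy-2,2-dimethyl-8-(3-methylbut-2-en-1-yl)-5-oxo-5,8-dihydro-2H-chromen-8-yl]methyl}-2,6-dimethylhepta-2,6-dienoic acid | C=C(C)[C@H](C/C=C(\C)C(=O)O)C[C@@]1(CC=C(C)C)C(O)=C(C(=O)c2ccccc2)C(=O)C2=C1OC(C)(C)C=C2 | target

**Count**

Total steps: 12. Longest linear sequence: 9 steps (steps 1, 2, 3, 4, 8, 9, 10, 11, 12).

**Steps most likely to fail**

1. Step 9 (proposed new method). The allylic ether may not ionise, the ion pair may simply re-close to the five-membered ring, or the palladium hydride may move the isopropenyl double bond of the side chain. The fallback uses known chemistry and sets out from 15. The dihydrofuran is opened reductively by palladium-catalysed hydrostannolysis of the allylic aryl ether (Pd(PPh3)4, Bu3SnH, AcOH, CH2Cl2, rt; hydride delivered to the unsubstituted allyl terminus) to give the ortho-prenyl phenol F1. F1 is then cyclised by dehydrogenation with DDQ (benzene, 80 °C; hydride abstraction to the ortho-quinone methide and oxa-6π closure on the only free phenol). This returns to the route at 17.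

2. Step 11. Alkylation may take place at oxygen or at the ring-fusion carbon C4a instead of C8, and the facial selectivity may be poor because the ligand has to override the remote C5 centre. The fallback sets out from 18 and replaces η3-allyl palladium control by chiral ion-pair control. Alkylative dearomatisation is run with prenyl bromide under phase-transfer conditions (CsOH·H2O, toluene, –40 °C, O-allyl-N-(9-anthracenylmethyl)cinchonidinium bromide). The product mixture is resolved by preparative HPLC, in which the unwanted (8R) epimer F2, a diastereomer, is removed. This returns to the route at 20.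

3. Step 8. Oxidative addition at the doubly ortho-substituted aryl bromide may be slow, the organozinc may be lost by protonation, and zerovalent palladium may begin to ionise the allylic ether. The fallback sets out from 13 and 7 and joins them directly by nickel-catalysed reductive cross-electrophile coupling (NiBr2(dme), 4,4'-di-tert-butyl-2,2'-bipyridine, Mn powder, NaI, DMA, 60 °C). This needs neither a preformed organozinc nor zerovalent palladium and returns to the route at 15; no new compound arises (F0).

**Further compounds**

F1 | step 9 | ethyl (2E,5R)-5-{[2,4-diacetoxy-3-benzoyl-6-hydroxy-5-(3-methylbut-2-en-1-yl)phenyl]methyl}-2,6-dimethylhepta-2,6-dienoate | C=C(C)[C@H](C/C=C(\C)C(=O)OCC)Cc1c(OC(C)=O)c(C(=O)c2ccccc2)c(OC(C)=O)c(CC=C(C)C)c1O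
F2 | step 11 | ethyl (2E,5R)-5-{[(8R)-6-benzoyl-7-hydroxy-2,2-dimethyl-8-(3-methylbut-2-en-1-yl)-5-oxo-5,8-dihydro-2H-chromen-8-yl]methyl}-2,6-dimethylhepta-2,6-dienoate | C=C(C)[C@H](C/C=C(\C)C(=O)OCC)C[C@]1(CC=C(C)C)C(O)=C(C(=O)c2ccccc2)C(=O)C2=C1OC(C)(C)C=C2
F0 | step 8 | none | none
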